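All runs were computed with made-up constants; the scatter is artificial.

At early times I had two earlier runs of a closed, stirred flask in which starting material takes up dissolved gas, fed from a held gas phase, to give target.

| flask | starting material | gas phase | remark | time |
|---|---|---|---|---|
| dawn | 5 mM | 1.1 mM (held) | run made earlier |  |
| spring | 20 mM | 1.1 mM (held) | run made earlier |  |
| flask | 10 mM | 1.1 mM (held) |  | 12 h |

| run | time / h | target / % |
|---|---|---|
| dawn | 1.33 | 26.9 |
| dawn | 3.00 | 57.8 |
| dawn | 4.00 | 69.7 |
| dawn | 6.00 | 84.1 |
| dawn | 8.00 | 77.0 |
| spring | 1.33 | 8.2 |
| spring | 3.00 | 15.0 |
| spring | 4.00 | 19.0 |
| spring | 6.00 | 26.6 |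
| spring | 8.00 | 31.3 |

(scatter of a reading: 1 percentage point)

- at the start none of the gas phase is in solution

- target at 12 h, in percent of the starting material charged
- concentration of dissolved gas in solution at 80 min, in percent of saturation
- the change that raises the amount of target at 12 h, in percent of the starting material charged most ("none" if none brings more than 2 percentage points) (eta / delta / none)
- amount of target at 12 h, in percent of the starting material charged, after eta

- eta: doubling the transfer coefficient of the gas phase, all else as stated
- delta: doubling the saturation concentration of gas phase, all else as stated

Dawn had made target at 1.01 mM h⁻¹ by its first reading and spring at 1.23 mM h⁻¹, so the pace grew far less than the charge. I therefore took the gas transfer as the rate-limiting step, with each gas molecule taken up by starting material as it arrived. The mean of the two gave a supply r of 1.12 mM h⁻¹, and the charge divided by r gave the clearing time t_c 8.91 h, when the flask's starting material should stop taking up the gas.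

With the main step by itself, I reckoned the flask's charge as target by t_c and kept from then on. Adding the losses during the run, I read that spring at 8.00 h held 69.7% of what r had delivered, while dawn peaked in the readings at 84.1%; the flask's charge lies between theirs, so I took the mean, 76.9%. Adding the loss after clearing, I read from dawn's fall past its own t_c of 4.46 h a first-order rate of 0.0441 h⁻¹, which took my estimate for the flask to 67.1% at 12 h. Eta doubles r and so halves t_c, and with the same share I reckoned 55.1% after it, a loss and no gain. Delta doubles r as well, so I expected no gain from it either.

The forecast said 69% of target, dissolved gas at 8% of saturation, none as the best change and 62% of target after eta, which is above my estimate; of the doubled supply it said “The target then decays longer”.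

The flask gave 66.0% of target, with none as the best change and 52.9% of target after eta, 9.1 percentage points under the forecast. Its dissolved gas stood at 4.02% of saturation at 80 min.

The steps that ran were these.

    2 dissolved gas → self-condensation product (k = 53.0 M⁻¹ h⁻¹)
    dissolved gas + target → over-reacted product (k = 80.6 M⁻¹ h⁻¹)
    starting material + dissolved gas → target (k = 2990 M⁻¹ h⁻¹)
    gas phase ⇌ dissolved gas, rate k4*(csat - [dissolved gas]) (kL = 1.07 h⁻¹)
    starting material + target → side product (k = 8.27 M⁻¹ h⁻¹)

Either side of t_c, the flask held 28.0% starting material with 0.115 mM dissolved gas at 6.00 h, then 0.0184% with 0.683 mM at 12.0 h. For the neighbouring flask with 6.0 mM, t_c is 5.35 h, leaving 6.65 h past clearing, twice the flask's 3.09 h. That neighbour gave 61.5% target, 9.33% side product and 29.2% over-reacted product, twice the flask's 14.1%.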